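**Strategy**

Everything rests on disconnecting N1–C7a in both indoles at the same time. Bromine sits on C6, which is para to C3a, so each benzenoid ring can be carried as a 4-bromophenyl ring whose two ortho C–H bonds are identical; a nitrene generated on the future C2 can therefore only deliver the 6-bromoindole. In one operation the key step forms both N1–C7a bonds and closes both pyrrole rings on a preformed imidazole. Its substrate is a 1-(dimethylsulfamoyl)imidazole bearing a 2-azido-1-(4-bromophenyl)vinyl arm at C2 and at C4, built from 4-iodoimidazole, two 4-bromobenzaldehyde units, a sulfonium methylide carbon and azide.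

Key step: step 8

Remark: a dehydration cannot fix the alkene geometry, so 14 is carried as a mixture of alkene isomers (the E,E isomer, each azide cis to the aryl ring, is drawn), all of which converge on the same azirine in step 8; the carbinols, epoxides, azido alcohols and azirines are likewise stereoisomer mixtures whose stereocentres are all erased later.

**Route**

Step 1
Reactants: 1 4-iodo-1H-imidazole; 2 dimethylsulfamoyl chloride
Product: 3 4-iodo-N,N-dimethyl-1H-imidazole-1-sulfonamide
Conditions: Me2NSO2Cl, Et3N, CH2Cl2, 0 °C → rt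
Reagents that add atoms: dimethylsulfamoyl chloride (2), CN(C)S(=O)(=O)Cl
Why: N-sulfonylation of the imidazole under base is expected to place the sulfamoyl group on the nitrogen remote from iodine (the less hindered 1,4-isomer), where it later directs C2 metalation and deactivates the heterocycle.

Step 2
Reactants: 3 4-iodo-N,N-dimethyl-1H-imidazole-1-sulfonamide; 4 4-bromobenzaldehyde
Product: 6 2-[(4-bromophenyl)(hydroxy)methyl]-4-iodo-N,N-dimethyl-1H-imidazole-1-sulfonamide (racemic), via 2-lithioimidazole 5 (not isolated)
Conditions: LiN(iPr)2, THF, −78 °C; then 4, −78 °C; aq NH4Cl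
Reagents that add atoms: 4-bromobenzaldehyde (4), O=Cc1ccc(Br)cc1
Why: Directed deprotonation with a non-nucleophilic lithium amide should remove the most acidic ring proton (C2–H, flanked by both nitrogens and the coordinating sulfamoyl group) without touching the C–I bond, and 1,2-addition of the 2-lithioimidazole to the aldehyde gives the carbinol, whose uncontrolled stereocentre is erased in step 4.

Step 3
Reactants: 6 2-[(4-bromophenyl)(hydroxy)methyl]-4-iodo-N,N-dimethyl-1H-imidazole-1-sulfonamide; 4 4-bromobenzaldehyde
Product: 8 2,4-bis[(4-bromophenyl)(hydroxy)methyl]-N,N-dimethyl-1H-imidazole-1-sulfonamide (mixture of diastereomers), via dimagnesium species 7 (not isolated)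
Conditions: iPrMgCl (2.2 equiv), THF, −20 → 0 °C; then 4, 0 °C → rt; aq NH4Cl
Reagents that add atoms: 4-bromobenzaldehyde (4), O=Cc1ccc(Br)cc1
Why: Iodine–magnesium exchange (the first equivalent of iPrMgCl only deprotonates the hydroxyl) gives a C4 Grignard reagent that cannot isomerise to the now substituted C2 and adds to the aldehyde, while the aryl bromides are inert to iPrMgCl at this temperature; the diastereomer mixture is irrelevant because both carbinols are oxidised next.

Step 4
Reactants: 8 2,4-bis[(4-bromophenyl)(hydroxy)methyl]-N,N-dimethyl-1H-imidazole-1-sulfonamide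
Product: 9 2,4-bis(4-bromobenzoyl)-N,N-dimethyl-1H-imidazole-1-sulfonamide
Conditions: activated MnO2 (excess), CH2Cl2, rt
Reagents that add atoms: none
Why: MnO2 oxidation of benzylic, heteroaryl-flanked secondary alcohols to ketones is neutral and selective, so the sulfamoyl group, the aryl bromides and the imidazole are untouched and both stereocentres disappear.

Step 5
Reactants: 9 2,4-bis(4-bromobenzoyl)-N,N-dimethyl-1H-imidazole-1-sulfonamide; 10 trimethylsulfonium iodide
Product: 11 2,4-bis[2-(4-bromophenyl)oxiran-2-yl]-N,N-dimethyl-1H-imidazole-1-sulfonamide (mixture of diastereomers)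
Conditions: Me3S+ I−, KN(SiMe3)2, THF, 0 °C → rt
Reagents that add atoms: trimethylsulfonium iodide (10), C[S+](C)C.[I-]
Why: Corey–Chaykovsky epoxidation, in which the sulfonium methylide adds to each non-enolisable, electron-poor ketone and the betaine closes to the terminal epoxide with loss of dimethyl sulfide; the non-nucleophilic silylamide base in THF is chosen to spare the N–S bond, and the two uncontrolled stereocentres are destroyed in step 7.

Step 6
Reactants: 11 2,4-bis[2-(4-bromophenyl)oxiran-2-yl]-N,N-dimethyl-1H-imidazole-1-sulfonamide; 12 sodium azide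
Product: 13 2,4-bis[2-azido-1-(4-bromophenyl)-1-hydroxyethyl]-N,N-dimethyl-1H-imidazole-1-sulfonamide (mixture of diastereomers)
Conditions: NaN3, NH4Cl, DMF/H2O, 65 °C
Reagents that add atoms: sodium azide (12), [N-]=[N+]=[N-].[Na+]
Why: Azide should open each 2,2-disubstituted epoxide by SN2 attack at the unhindered CH2 carbon, since the electron-poor imidazole disfavours ionisation at the quaternary benzylic carbon, and NH4Cl buffers the alkoxide so that the N–S bond survives; the tertiary stereocentres remain as an inconsequential mixture.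

Step 7
Reactants: 13 2,4-bis[2-azido-1-(4-bromophenyl)-1-hydroxyethyl]-N,N-dimethyl-1H-imidazole-1-sulfonamide
Product: 14 2,4-bis[2-azido-1-(4-bromophenyl)ethenyl]-N,N-dimethyl-1H-imidazole-1-sulfonamide (mixture of alkene isomers; the E,E isomer is drawn)
Conditions: Ph2S[OC(CF3)2Ph]2 (Martin sulfurane), CH2Cl2, 0 °C → rt
Reagents that add atoms: none
Why: Dehydration of a tertiary alcohol with the sulfurane proceeds at room temperature through an alkoxysulfonium intermediate, and because the only β-hydrogens are those of the azide-acidified CH2N3 group, elimination can only give the 2-azidovinyl unit; the low temperature protects the thermally labile vinyl azides, and the alkene geometry is not controlled.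

Step 8
Reactants: 14 2,4-bis[2-azido-1-(4-bromophenyl)ethenyl]-N,N-dimethyl-1H-imidazole-1-sulfonamide
Product: 16 2,4-bis(6-bromo-1H-indol-3-yl)-N,N-dimethyl-1H-imidazole-1-sulfonamide, via bis(2H-azirine) 15 (not isolated)
Conditions: PhMe (0.02 M), 4 Å MS, 100 °C; then Rh2(O2CC3F7)4 (5 mol %), 100 °C
Reagents that add atoms: none
Why: Heating expels N2 from each vinyl azide to give the 2-aryl-2-imidazolyl-2H-azirine, so every alkene isomer of 14 converges on 15, and the dirhodium tetracarboxylate then opens the strained azirine C–N bond to a rhodium-bound vinyl nitrenoid. The closest known reaction type is the thermal or dirhodium-carboxylate-catalysed conversion of β-aryl vinyl azides and 2-aryl-2H-azirines into indoles (nitrene indolisation of the Hemetsberger–Knittel kind). Each pyrrole ring closes by a 6π-electron, five-atom electrocyclisation of the N–C2=C3–C3a=C7a unit, in which nitrogen bonds to an ortho carbon of the 4-bromophenyl ring (N1–C7a), and a 1,5-hydrogen shift then restores the benzenoid ring and delivers the N–H indole. No stereocentre is created, and regiochemistry is automatic because bromine is para to the carbon that becomes C3a, so both ortho positions are equivalent and only the 6-bromo isomer can form. The selectivity required is amination of the aryl ring in preference to N3 or C5 of the imidazole. It should be secured by the N1 sulfamoyl group, which lowers the basicity of N3 and the nucleophilicity of C5, makes closure of the C4 arm onto N3 lead to an N-sulfonylimidazolium ylide with no neutral valence structure, and pushes the C2 arm out of the coplanar conformation that N–N closure needs, together with the known preference of dirhodium carboxylate nitrenoids for arene C–H amination.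

Step 9
Reactants: 16 2,4-bis(6-bromo-1H-indol-3-yl)-N,N-dimethyl-1H-imidazole-1-sulfonamide
Product: 17 nortopsentin A [2,4-bis(6-bromo-1H-indol-3-yl)-1H-imidazole]
Conditions: 2 M aq HCl, EtOH, 80 °C; basic work-up
Reagents that add atoms: none
Why: Acid-catalysed hydrolysis of the N-sulfamoyl group (N–S cleavage after protonation of N3, which turns the imidazole into a leaving group) is the standard release of this protecting group; the indoles are shielded from acid-induced oligomerisation by the C3 imidazolium substituent, and the aryl bromides are inert.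

**Compound list**

1 | 4-iodo-1H-imidazole | Ic1c[nH]cn1 | starting material
2 | dimethylsulfamoyl chloride | CN(C)S(=O)(=O)Cl | starting material
3 | 4-iodo-N,N-dimethyl-1H-imidazole-1-sulfonamide | CN(C)S(=O)(=O)n1cnc(I)c1 | intermediate
4 | 4-bromobenzaldehyde | O=Cc1ccc(Br)cc1 | starting material
5 | 2-lithio-4-iodo-N,N-dimethylimidazole-1-sulfonamide (not isolated) | CN(C)S(=O)(=O)n1cc(I)nc1[Li] | intermediate
6 | 2-[(4-bromophenyl)(hydroxy)methyl]-4-iodo-N,N-dimethyl-1H-imidazole-1-sulfonamide (racemic) | CN(C)S(=O)(=O)n1cc(I)nc1C(O)c1ccc(Br)cc1 | intermediate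
7 | C4-chloromagnesio chloromagnesium alkoxide derived from 6 (not isolated; racemic) | CN(C)S(=O)(=O)n1cc([Mg]Cl)nc1C(O[Mg]Cl)c1ccc(Br)cc1 | intermediate
8 | 2,4-bis[(4-bromophenyl)(hydroxy)methyl]-N,N-dimethyl-1H-imidazole-1-sulfonamide (mixture of diastereomers) | CN(C)S(=O)(=O)n1cc(C(O)c2ccc(Br)cc2)nc1C(O)c1ccc(Br)cc1 | intermediate
9 | 2,4-bis(4-bromobenzoyl)-N,N-dimethyl-1H-imidazole-1-sulfonamide | CN(C)S(=O)(=O)n1cc(C(=O)c2ccc(Br)cc2)nc1C(=O)c1ccc(Br)cc1 | intermediate
10 | trimethylsulfonium iodide | C[S+](C)C.[I-] | starting material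
11 | 2,4-bis[2-(4-bromophenyl)oxiran-2-yl]-N,N-dimethyl-1H-imidazole-1-sulfonamide (mixture of diastereomers) | CN(C)S(=O)(=O)n1cc(C2(c3ccc(Br)cc3)CO2)nc1C1(c2ccc(Br)cc2)CO1 | intermediate
12 | sodium azide | [N-]=[N+]=[N-].[Na+] | starting material
13 | 2,4-bis[2-azido-1-(4-bromophenyl)-1-hydroxyethyl]-N,N-dimethyl-1H-imidazole-1-sulfonamide (mixture of diastereomers) | CN(C)S(=O)(=O)n1cc(C(O)(CN=[N+]=[N-])c2ccc(Br)cc2)nc1C(O)(CN=[N+]=[N-])c1ccc(Br)cc1 | intermediate
14 | 2,4-bis[2-azido-1-(4-bromophenyl)ethenyl]-N,N-dimethyl-1H-imidazole-1-sulfonamide (E,E isomer drawn, each azide cis to the aryl ring; used as the mixture of alkene isomers) | CN(C)S(=O)(=O)n1cc(/C(=C/N=[N+]=[N-])c2ccc(Br)cc2)nc1/C(=C/N=[N+]=[N-])c1ccc(Br)cc1 | intermediate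
15 | 2,4-bis[2-(4-bromophenyl)-2H-azirin-2-yl]-N,N-dimethyl-1H-imidazole-1-sulfonamide (not isolated; mixture of diastereomers) | CN(C)S(=O)(=O)n1cc(C2(c3ccc(Br)cc3)C=N2)nc1C1(c2ccc(Br)cc2)C=N1 | intermediate
16 | 2,4-bis(6-bromo-1H-indol-3-yl)-N,N-dimethyl-1H-imidazole-1-sulfonamide | CN(C)S(=O)(=O)n1cc(-c2c[nH]c3cc(Br)ccc23)nc1-c1c[nH]c2cc(Br)ccc12 | intermediate
17 | nortopsentin A, 2,4-bis(6-bromo-1H-indol-3-yl)-1H-imidazole (no stereocentres) | Brc1ccc2c(-c3c[nH]c(-c4c[nH]c5cc(Br)ccc45)n3)c[nH]c2c1 | target

**Step count and risks**

Total step count: 9. Longest linear sequence: 9 steps (the route is fully linear, 1 → 17).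

Steps most likely to fail, in order of risk:

1. Step 8. What may go wrong: the nitrenoid of the C2 arm may close onto the lone pair of N3 (N–N bond formation to a fused pyrazole) faster than onto the aryl ring. A 1,2-hydrogen shift of the vinyl nitrene to a ketenimine that ends as a nitrile, or sequestration of the catalyst by the heterocycle, may also intervene. The fallback gives up the nitrene closure and joins preformed 6-bromoindole rings to the imidazole by cross-coupling. It sets out from 3 and returns at 16.
   - Deprotonation of 3 at C2 with LiN(iPr)2 (through 5) and quenching with I2 should give 2,4-diiodo-N,N-dimethyl-1H-imidazole-1-sulfonamide F1.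
   - Commercial 6-bromo-1H-indole would be N-silylated (NaH, iPr3SiCl, THF) to 6-bromo-1-(triisopropylsilyl)-1H-indole F2.
   - Iridium-catalysed C–H borylation, directed to C3 by the bulky silyl group ([Ir(OMe)(cod)]2, 4,4′-di-tert-butyl-2,2′-bipyridine, B2pin2, THF, 60 °C), should give 6-bromo-3-(4,4,5,5-tetramethyl-1,3,2-dioxaborolan-2-yl)-1-(triisopropylsilyl)-1H-indole F3.
   - Twofold Suzuki–Miyaura coupling of F1 with F3 (Pd(PPh3)4, aq Na2CO3, DME, 80 °C), in which the C–I bonds react ahead of the C–Br bonds, should give 2,4-bis[6-bromo-1-(triisopropylsilyl)-1H-indol-3-yl]-N,N-dimethyl-1H-imidazole-1-sulfonamide F4.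
   - TBAF in THF removes both silyl groups and rejoins the route at 16.

2. Step 7. What may go wrong: ionisation-type side reactions (substitution or aryl migration) at the congested tertiary centres may outpace elimination, or N2 may be lost from the product during a slow reaction. The fallback builds the azidovinyl units by olefination and not by elimination. It sets out from 9 and returns at 14.
   - Boron–Wittig olefination of 9 with lithiated bis(pinacolato)borylmethane (CH2(Bpin)2, lithium 2,2,6,6-tetramethylpiperidide, THF, −78 °C → rt) should give 2,4-bis[1-(4-bromophenyl)-2-(4,4,5,5-tetramethyl-1,3,2-dioxaborolan-2-yl)ethenyl]-N,N-dimethyl-1H-imidazole-1-sulfonamide F5 (mixture of alkene isomers).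
   - Copper-promoted azidodeboronation (NaN3, Cu(OAc)2, MeOH, rt, air), to which aryl bromides are inert, converts each C–B bond into a C–N3 bond and returns to the route at 14 without passing through 11 or 13.

3. Step 5. What may go wrong: the basic ylide medium may attack the N–S bond of the doubly acylated, hence activated, imidazole (loss of the protecting group), or epoxidation of the C2 ketone next to the sulfamoyl group may stay incomplete. The fallback separates carbon transfer from oxygen transfer and avoids basic nucleophiles. It sets out from 9 and returns at 11.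
   - Methylenation of 9 with the Tebbe reagent Cp2Ti(μ-Cl)(μ-CH2)AlMe2 (THF/PhMe, 0 °C) should give 2,4-bis[1-(4-bromophenyl)ethenyl]-N,N-dimethyl-1H-imidazole-1-sulfonamide F6.
   - Epoxidation of both 1,1-disubstituted alkenes with dimethyldioxirane (acetone, 0 °C → rt) returns to the route at 11.

Further compounds
F1 | step 8 | 2,4-diiodo-N,N-dimethyl-1H-imidazole-1-sulfonamide | CN(C)S(=O)(=O)n1cc(I)nc1I
F2 | step 8 | 6-bromo-1-(triisopropylsilyl)-1H-indole | CC(C)[Si](C(C)C)(C(C)C)n1ccc2ccc(Br)cc21
F3 | step 8 | 6-bromo-3-(4,4,5,5-tetramethyl-1,3,2-dioxaborolan-2-yl)-1-(triisopropylsilyl)-1H-indole | CC(C)[Si](C(C)C)(C(C)C)n1cc(B2OC(C)(C)C(C)(C)O2)c2ccc(Br)cc21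
F4 | step 8 | 2,4-bis[6-bromo-1-(triisopropylsilyl)-1H-indol-3-yl]-N,N-dimethyl-1H-imidazole-1-sulfonamide | CN(C)S(=O)(=O)n1cc(-c2cn([Si](C(C)C)(C(C)C)C(C)C)c3cc(Br)ccc23)nc1-c1cn([Si](C(C)C)(C(C)C)C(C)C)c2cc(Br)ccc12
F5 | step 7 | 2,4-bis[1-(4-bromophenyl)-2-(4,4,5,5-tetramethyl-1,3,2-dioxaborolan-2-yl)ethenyl]-N,N-dimethyl-1H-imidazole-1-sulfonamide (mixture of alkene isomers) | CN(C)S(=O)(=O)n1cc(C(=CB2OC(C)(C)C(C)(C)O2)c2ccc(Br)cc2)nc1C(=CB1OC(C)(C)C(C)(C)O1)c1ccc(Br)cc1
F6 | step 5 | 2,4-bis[1-(4-bromophenyl)ethenyl]-N,N-dimethyl-1H-imidazole-1-sulfonamide | CN(C)S(=O)(=O)n1cc(C(=C)c2ccc(Br)cc2)nc1C(=C)c1ccc(Br)cc1
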